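Think in molar per minute: in the blue and teal runs, while solid D lay in the flask, X grew at a steady pace in that unit, and that pace is what you carry here.

| setting | green | teal | blue | cedar | oak | elm | birch | alder | ash |
|---|---|---|---|---|---|---|---|---|---|
| D | 0.016 M | 0.12 M | 0.050 M | 0.025 M | 0.025 M | 0.012 M | 0.050 M | 0.050 M | 0.080 M |
| J | 0.28 mM | 0.28 mM | 0.29 mM | 0.60 mM | 0.10 mM | 0.080 mM | 0.28 mM | 0.10 mM | 0.20 mM |
| remark | run made earlier | run made earlier | run made earlier |  |  |  |  |  |  |
| time |  |  |  | 2.5 h | 2.5 h | 2.5 h | 2.5 h | 2.5 h | 2.5 h |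

- green (time / min: X / %, D / %): 20.0: 33.3, 0.1; 40.0: 55.9, 0; 60.0: 71.6, 0.8; 80.0: 80.3, 0
- teal (time / min: X / %, D / %): 10.0: 2.3, 82.1; 25.0: 7.4, 76.6; 50.0: 16.1, 68.7; 80.0: 23.8, 60.5
- blue (time / min: X / %, D / %): 10.0: 7.2, 58.4; 25.0: 18.6, 45.8; 50.0: 37.9, 26.2; 80.0: 59.3, 3.6

(scatter of a reading: 0.5 percentage points)

- solid, in amounts per volume of the solution: D
- at the start none of D is in solution

* ranking by amount of X, in percent of the D charged, from high to low, at 2.5 h (cedar / oak / elm / birch / alder / ash)
* the amount of X, in percent of the D charged of the flask you put first, at 2.5 h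
* the amount of X, in percent of the D charged of the flask you put last, at 2.5 h

The first rung is dissolving. By difference, the teal run holds 0.0187 M of dissolved monomer at its first reading, so the solution had filled by 10.0 min. The next rung is the green run, fully dissolved and pseudo-first-order in dissolved monomer at fixed J: its last reading gives 0.0203 min⁻¹, a lifetime of 49.3 min, longer than that filling. The blue run's gain in X between its first and last readings gives 3.72 × 10⁻⁴ M min⁻¹, the feed rate: the pace of X while solid remains. Dividing it by the green constant puts the ceiling of dissolved monomer at 0.0183 M. The next rung is the clearing time, the charge minus this ceiling, divided by the feed rate.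

The runs hold J near one value, so its order is unmeasured. My own choice is a feed rate scaling with the square root of J, as for chains ending in pairs. Ash then feeds at 3.09 × 10⁻⁴ M min⁻¹ and clears at 200 min, later than the asked time, so I reckon X in ash at 57.9%. Alder clears at 145 min, just inside the asked time. Putting that back in for the decay after clearing gives X in alder at 65.5%, more than in ash, so I put ash last. The same round gives cedar a feed rate of 5.35 × 10⁻⁴ M min⁻¹ and X at 98.7%, and I put cedar on top.

The forecast differs on J: “I assume first order (living chains)”. It gives cedar > birch > oak > elm > ash > alder, with 99.7% first and 40.5% last.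

The flasks give cedar > birch > oak > elm > alder > ash, with 98.8% first and 55.3% last; alder stands at 63.1%.

    J → 2 Q (k = 0.00380 min⁻¹)
    G + Q → Z + X (k = 6.40 × 10⁵ M⁻¹ s⁻¹)
    G + Z → X + Z, rate k3*[Z]*[G] (k = 17000 M⁻¹ s⁻¹)
    2 Z → L (k = 3.80 × 10⁷ M⁻¹ s⁻¹)
    D ⇌ G, rate k5*(cs5 - [G]) while solid is left; crystals form when [G] > cs5 (solubility = 19.0 mM, k = 0.510 min⁻¹)

Now take the neighbour of cedar, charged with 0.10 M of D at cedar's J. Reckoned with cedar's feed rate of 5.35 × 10⁻⁴ M min⁻¹, its clearing time is 153 min, later than the asked time, and the steady pace gives X 80.3%. The neighbour stands at 75.2% of X, with 18.1% as G, and solid D is still there at 6.66%.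

(The numbers in the tables are calculated for an exercise.)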